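**Plan**

1. Atom labels (bicyclo[3.2.1]octan-8-one core): C1 allyl bridgehead, C2 CH2, C3 CH(OMe), C4 CH(OH), C5 OMe bridgehead, C6 CH(aryl), C7 CH(CH3), C8 C=O. The six-membered ring is C1–C2–C3–C4–C5–C8; the five-membered ring B is C1–C7–C6–C5–C8.
2. Enabling feature: C5 is a methoxy-bearing bridgehead between the C8 ketone and C4, i.e. an α-methoxy ketone. The retrosynthesis cuts C4–C5 and returns C4 to C8 (retro-semipinacol). This gives a cis-fused bicyclo[3.3.0]octane with a tertiary C8–OH next to a C5 dimethyl ketal, in which ring A (C1–C2–C3–C4–C8) is only five-membered.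
3. Further cuts: C3–O and C4–O (syn-dihydroxylation of a C3=C4 alkene), C4–C8 (intramolecular alkenyllithium addition), C1–allyl and C1–C2 (two enolate alkylations), C5–O (ketal from an α-sulfenyl ketone), C6–aryl and C7–CH3 (two conjugate additions to a cyclopentenone).
4. Forward order of rings: ring B comes from a commercial cyclopentenone; ring A is closed as a cyclopentene onto C8 (step 8); in the last step ring A is enlarged by one atom (C5 inserted between C4 and C8) to the six-membered ring, which creates the bicyclo[3.2.1]octane.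
5. Stereochemistry: absolute configuration from (S)-4-silyloxycyclopentenone (cuprate anti to OSi sets C7, the oxygenated centre is then eliminated). C6 comes from anti addition next to C7, C1 from the order of the two alkylations (second one anti to the C7 methyl), C8 from the enforced cis ring fusion, C3/C4 from hydroxyl-directed convex-face OsO4, and C5 from the suprafacial shift in the rigid bicycle.

Key step: step 11

Remark: compounds 1, 4 (as a THF solution) and 10 are taken as catalogue compounds; the hydroxy ketals 18, 20 and 22 are acid-labile and should be purified on base-washed silica.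

**Route**

Step 1
Reactants: 1 (S)-4-(tert-butyldimethylsilyloxy)cyclopent-2-en-1-one
Product: 3 (S)-4-methylcyclopent-2-en-1-one, via trans-β-silyloxy ketone 2 (not isolated)
Conditions: Me2CuLi, Et2O, −78 °C; aq. NH4Cl; then DBU, CH2Cl2, 0 °C
Reagents that add atoms: lithium dimethylcuprate, [Li+].C[Cu-]C
Why: Conjugate addition of the cuprate anti to the silyloxy group sets the methyl-bearing centre (future C7), and E1cB loss of silanolate then moves the enone to the other side with that centre intact (conjugate addition–β-elimination).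

Step 2
Reactants: 3 (S)-4-methylcyclopent-2-en-1-one; 4 (3,4,5-trimethoxyphenyl)magnesium bromide
Product: 6 (2S,3S,4S)-4-methyl-2-(phenylsulfanyl)-3-(3,4,5-trimethoxyphenyl)cyclopentan-1-one, via bromomagnesium enolate 5 (not isolated)
Conditions: CuBr·SMe2 (10 mol%), THF, −40 °C; then PhSO2SPh, −40 → 0 °C; aq. NH4Cl
Reagents that add atoms: S-phenyl benzenethiosulfonate, O=S(=O)(Sc1ccccc1)c1ccccc1
Why: Copper-catalysed 1,4-addition of the aryl Grignard reagent should occur anti to the neighbouring methyl group (sets C6, aryl trans to methyl), and the regiodefined enolate is sulfenylated at C5 (tandem conjugate addition–enolate trapping), whose configuration is of no consequence.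

Step 3
Reactants: 6 (2S,3S,4S)-4-methyl-2-(phenylsulfanyl)-3-(3,4,5-trimethoxyphenyl)cyclopentan-1-one
Product: 9 (3S,4S)-2,2-dimethoxy-4-methyl-3-(3,4,5-trimethoxyphenyl)cyclopentan-1-one, via α-chloro sulfide 7 (not isolated), via O,S-ketal 8 (not isolated)
Conditions: N-chlorosuccinimide, CH2Cl2, 0 °C; then AgOSO2CF3 (2.2 equiv), 2,6-lutidine, MeOH, −20 → 20 °C
Reagents that add atoms: methanol, CO
Why: Chlorination at sulfur gives the α-chloro sulfide, whose Pummerer-type thionium ion is captured by methanol, and silver-assisted loss of thiolate followed by a second capture gives the dimethyl ketal, so that C5 reaches the ketone oxidation level without becoming a stereocentre and C6 is not touched.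

Step 4
Reactants: 10 ethyl (Z)-3-iodoprop-2-enoate
Product: 11 (Z)-3-iodoprop-2-en-1-ol
Conditions: iBu2AlH (2.2 equiv), CH2Cl2, −78 → 0 °C; aq. KNaC4H4O6
Reagents that add atoms: none
Why: 1,2-Reduction of the ester by the aluminium hydride should give the allylic alcohol with the (Z)-iodoalkene unchanged.

Step 5
Reactants: 11 (Z)-3-iodoprop-2-en-1-ol
Product: 12 (Z)-3-bromo-1-iodoprop-1-ene
Conditions: CBr4, PPh3, CH2Cl2, 0 °C
Reagents that add atoms: carbon tetrabromide, BrC(Br)(Br)Br
Why: Appel bromination of the primary allylic alcohol under neutral conditions keeps the alkene geometry.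

Step 6
Reactants: 9 (3S,4S)-2,2-dimethoxy-4-methyl-3-(3,4,5-trimethoxyphenyl)cyclopentan-1-one; 12 (Z)-3-bromo-1-iodoprop-1-ene
Product: 14 (3S,4S,5S)-5-[(2Z)-3-iodoprop-2-en-1-yl]-2,2-dimethoxy-4-methyl-3-(3,4,5-trimethoxyphenyl)cyclopentan-1-one, via lithium enolate 13 (not isolated)
Conditions: LiN(iPr)2 (1.05 equiv), THF, −78 °C; then 12, −78 → −30 °C
Reagents that add atoms: none
Why: The ketal blocks C5, so the ketone can be deprotonated only at C1, and the enolate is alkylated by the reactive allylic bromide (enolate alkylation); the new centre is re-enolized in step 7.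

Step 7
Reactants: 14 (3S,4S,5S)-5-[(2Z)-3-iodoprop-2-en-1-yl]-2,2-dimethoxy-4-methyl-3-(3,4,5-trimethoxyphenyl)cyclopentan-1-one; 15 allyl bromide
Product: 17 (3S,4R,5R)-5-[(2Z)-3-iodoprop-2-en-1-yl]-2,2-dimethoxy-4-methyl-5-(prop-2-en-1-yl)-3-(3,4,5-trimethoxyphenyl)cyclopentan-1-one, via lithium enolate 16 (not isolated)
Conditions: LiN(iPr)2 (1.05 equiv), THF–DMPU, −78 °C; then allyl bromide, −78 → −20 °C
Reagents that add atoms: none
Why: Allyl bromide should attack the tetrasubstituted enolate on the face anti to the adjacent C7 methyl group (1,2-induction in cyclopentanone enolate alkylation), which makes quaternary C1 with allyl trans and the iodoallyl arm cis to methyl.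

Step 8
Reactants: 17 (3S,4R,5R)-5-[(2Z)-3-iodoprop-2-en-1-yl]-2,2-dimethoxy-4-methyl-5-(prop-2-en-1-yl)-3-(3,4,5-trimethoxyphenyl)cyclopentan-1-one
Product: 18 (3aS,5S,6R,6aR)-4,4-dimethoxy-6-methyl-6a-(prop-2-en-1-yl)-5-(3,4,5-trimethoxyphenyl)-1,3a,4,5,6,6a-hexahydropentalen-3a-ol
Conditions: t-BuLi (2.1 equiv), Et2O–THF, −100 → −78 °C; aq. NH4Cl
Reagents that add atoms: none
Why: Iodine–lithium exchange gives the (Z)-alkenyllithium, which adds at once to the non-enolizable C8 ketone (5-exo anionic cyclization); the three-atom tether allows only the cis-fused bicyclo[3.3.0]octene, so C4 enters C8 on the face of its own arm and the hydroxyl ends on the convex face.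

Step 9
Reactants: 18 (3aS,5S,6R,6aR)-4,4-dimethoxy-6-methyl-6a-(prop-2-en-1-yl)-5-(3,4,5-trimethoxyphenyl)-1,3a,4,5,6,6a-hexahydropentalen-3a-ol
Product: 20 (2S,3S,3aR,5S,6R,6aR)-4,4-dimethoxy-6-methyl-6a-(prop-2-en-1-yl)-5-(3,4,5-trimethoxyphenyl)octahydropentalene-2,3,3a-triol, via osmate ester 19 (not isolated)
Conditions: OsO4 (1.05 equiv), TMEDA (1.1 equiv), CH2Cl2, −78 °C; then ethylenediamine, 20 °C
Reagents that add atoms: osmium tetroxide, O=[Os](=O)(=O)=O
Why: The OsO4–diamine complex is delivered by hydrogen bonding to the tertiary allylic C8 hydroxyl (hydroxyl-directed syn-dihydroxylation), which should select the ring alkene over the remote allyl group and the convex face, giving C3–OH and C4–OH cis to C8–OH.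

Step 10
Reactants: 20 (2S,3S,3aR,5S,6R,6aR)-4,4-dimethoxy-6-methyl-6a-(prop-2-en-1-yl)-5-(3,4,5-trimethoxyphenyl)octahydropentalene-2,3,3a-triol
Product: 22 (2S,3S,3aR,5S,6R,6aR)-2,4,4-trimethoxy-6-methyl-6a-(prop-2-en-1-yl)-5-(3,4,5-trimethoxyphenyl)octahydropentalene-3,3a-diol, via stannylene acetal 21 (not isolated)
Conditions: Bu2SnO, MeOH, reflux, then evaporation; MeI, CsF, DMF, 20 °C
Reagents that add atoms: iodomethane, CI
Why: The cis-2,3-diol forms the dibutylstannylene acetal, and fluoride-promoted alkylation should take place at the less hindered C3 oxygen, remote from the fully substituted C8 (tin-mediated regioselective mono-O-alkylation), leaving the C4 and C8 hydroxyls free.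

Step 11
Reactants: 22 (2S,3S,3aR,5S,6R,6aR)-2,4,4-trimethoxy-6-methyl-6a-(prop-2-en-1-yl)-5-(3,4,5-trimethoxyphenyl)octahydropentalene-3,3a-diol
Product: 23 (1R,3S,4S,5S,6S,7R)-4-hydroxy-3,5-dimethoxy-7-methyl-1-(prop-2-en-1-yl)-6-(3,4,5-trimethoxyphenyl)bicyclo[3.2.1]octan-8-one
Conditions: Me3SiOSO2CF3 (0.2 equiv), 4 Å molecular sieves, CH2Cl2, −78 → −30 °C; Et3N, aq. NaHCO3
Reagents that add atoms: none
Why: The silyl triflate ionizes the C5 dimethyl ketal to an O-methyl oxocarbenium ion, and the C8–C4 bond, which stands on the concave face parallel to the empty orbital at C5, migrates from C8 to C5 while the C8 hydroxyl collapses to the ketone (semipinacol shift; methanol is the only by-product and the acid is regenerated). The closest known reaction type is the acid-induced ring expansion of α-hydroxy ketals (1-(1,1-dialkoxyalkyl)cycloalkanols) to 2-alkoxycycloalkanones. No ring is closed: the five-membered ring A (C1–C2–C3–C4–C8) grows by one atom into the six-membered ring C1–C2–C3–C4–C5–C8 because C5 is inserted between C4 and C8, and ring B thereby becomes the two-carbon-bridged cyclopentanone of the bicyclo[3.2.1]octane. C4 migrates with retention and arrives suprafacially on the ring-A face of C5, so the new stereocentre C5 (methoxy bridgehead) is fixed by the cis ring fusion set in step 8, and C1, C3, C4, C6 and C7 are untouched. The step needs the 1,2-shift to outrun loss of H6 to an enol ether, Prins-type capture by the allyl alkene and migration of the wrong bond. The substrate secures this because the C8–C1 bond lies in the plane of ring B and cannot overlap with the cationic centre, the migrating C4 carries an oxygen that raises its migratory aptitude, and the shift is driven by formation of the C8 carbonyl.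

**Compound list**

1 | (S)-4-(tert-butyldimethylsilyloxy)cyclopent-2-en-1-one | O=C1C=C[C@@H](O[Si](C)(C)C(C)(C)C)C1 | starting material
2 | (3S,4S)-4-(tert-butyldimethylsilyloxy)-3-methylcyclopentan-1-one (methyl trans to OSi) | O=C1C[C@H](C)[C@@H](O[Si](C)(C)C(C)(C)C)C1 | intermediate
3 | (S)-4-methylcyclopent-2-en-1-one | O=C1C=C[C@@H](C)C1 | intermediate
4 | (3,4,5-trimethoxyphenyl)magnesium bromide | COc1cc([Mg]Br)cc(OC)c1OC | starting material
5 | bromomagnesium enolate of trans-4-methyl-3-(3,4,5-trimethoxyphenyl)cyclopentanone (C1=C2 enolate) | Br[Mg]OC1=C[C@H](c2cc(OC)c(OC)c(OC)c2)[C@@H](C)C1 | intermediate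
6 | (2S,3S,4S)-4-methyl-2-(phenylsulfanyl)-3-(3,4,5-trimethoxyphenyl)cyclopentan-1-one (all-trans) | O=C1[C@@H](Sc2ccccc2)[C@H](c2cc(OC)c(OC)c(OC)c2)[C@@H](C)C1 | intermediate
7 | (3S,4S)-2-chloro-4-methyl-2-(phenylsulfanyl)-3-(3,4,5-trimethoxyphenyl)cyclopentan-1-one (C2 epimers) | O=C1C(Cl)(Sc2ccccc2)[C@H](c2cc(OC)c(OC)c(OC)c2)[C@@H](C)C1 | intermediate
8 | (3S,4S)-2-methoxy-4-methyl-2-(phenylsulfanyl)-3-(3,4,5-trimethoxyphenyl)cyclopentan-1-one (C2 epimers) | O=C1C(OC)(Sc2ccccc2)[C@H](c2cc(OC)c(OC)c(OC)c2)[C@@H](C)C1 | intermediate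
9 | (3S,4S)-2,2-dimethoxy-4-methyl-3-(3,4,5-trimethoxyphenyl)cyclopentan-1-one | O=C1C(OC)(OC)[C@H](c2cc(OC)c(OC)c(OC)c2)[C@@H](C)C1 | intermediate
10 | ethyl (Z)-3-iodoprop-2-enoate | CCOC(=O)/C=C\I | starting material
11 | (Z)-3-iodoprop-2-en-1-ol | OC/C=C\I | intermediate
12 | (Z)-3-bromo-1-iodoprop-1-ene | BrC/C=C\I | intermediate
13 | lithium enolate of 9 (enolate towards C5 of the cyclopentanone, i.e. core atom C1) | [Li]OC1=C[C@H](C)[C@@H](c2cc(OC)c(OC)c(OC)c2)C1(OC)OC | intermediate
14 | (3S,4S,5S)-5-[(2Z)-3-iodoprop-2-en-1-yl]-2,2-dimethoxy-4-methyl-3-(3,4,5-trimethoxyphenyl)cyclopentan-1-one (iodoallyl trans to methyl) | O=C1C(OC)(OC)[C@H](c2cc(OC)c(OC)c(OC)c2)[C@@H](C)[C@@H]1C/C=C\I | intermediate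
15 | allyl bromide (3-bromoprop-1-ene) | C=CCBr | starting material
16 | lithium enolate of 14 (tetrasubstituted enolate) | [Li]OC1=C(C/C=C\I)[C@H](C)[C@@H](c2cc(OC)c(OC)c(OC)c2)C1(OC)OC | intermediate
17 | (3S,4R,5R)-5-[(2Z)-3-iodoprop-2-en-1-yl]-2,2-dimethoxy-4-methyl-5-(prop-2-en-1-yl)-3-(3,4,5-trimethoxyphenyl)cyclopentan-1-one (iodoallyl cis, allyl trans to methyl) | O=C1C(OC)(OC)[C@H](c2cc(OC)c(OC)c(OC)c2)[C@@H](C)[C@@]1(CC=C)C/C=C\I | intermediate
18 | (3aS,5S,6R,6aR)-4,4-dimethoxy-6-methyl-6a-(prop-2-en-1-yl)-5-(3,4,5-trimethoxyphenyl)-1,3a,4,5,6,6a-hexahydropentalen-3a-ol (cis-fused; OH, allyl and aryl on the convex face, methyl on the concave face) | C=CC[C@]12CC=C[C@@]1(O)C(OC)(OC)[C@H](c1cc(OC)c(OC)c(OC)c1)[C@H]2C | intermediate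
19 | osmate ester of 18 (2,3-glycolate of hexavalent osmium, TMEDA-chelated) | C=CC[C@]12C[C@@H]3O[Os-2]4(=O)(=O)(O[C@@H]3[C@@]1(O)C(OC)(OC)[C@H](c1cc(OC)c(OC)c(OC)c1)[C@H]2C)[N+](C)(C)CC[N+]4(C)C | intermediate
20 | (2S,3S,3aR,5S,6R,6aR)-4,4-dimethoxy-6-methyl-6a-(prop-2-en-1-yl)-5-(3,4,5-trimethoxyphenyl)octahydropentalene-2,3,3a-triol (three hydroxyls cis) | C=CC[C@]12C[C@H](O)[C@H](O)[C@@]1(O)C(OC)(OC)[C@H](c1cc(OC)c(OC)c(OC)c1)[C@H]2C | intermediate
21 | 2,3-O-dibutylstannylene acetal of 20 | C=CC[C@]12C[C@@H]3O[Sn](CCCC)(CCCC)O[C@@H]3[C@@]1(O)C(OC)(OC)[C@H](c1cc(OC)c(OC)c(OC)c1)[C@H]2C | intermediate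
22 | (2S,3S,3aR,5S,6R,6aR)-2,4,4-trimethoxy-6-methyl-6a-(prop-2-en-1-yl)-5-(3,4,5-trimethoxyphenyl)octahydropentalene-3,3a-diol | C=CC[C@]12C[C@H](OC)[C@H](O)[C@@]1(O)C(OC)(OC)[C@H](c1cc(OC)c(OC)c(OC)c1)[C@H]2C | intermediate
23 | (1R,3S,4S,5S,6S,7R)-4-hydroxy-3,5-dimethoxy-7-methyl-1-(prop-2-en-1-yl)-6-(3,4,5-trimethoxyphenyl)bicyclo[3.2.1]octan-8-one | C=CC[C@]12C[C@H](OC)[C@H](O)[C@](OC)(C1=O)[C@H](c1cc(OC)c(OC)c(OC)c1)[C@H]2C | target

**Step count and risks**

Total step count: 11. Longest linear sequence: 9 steps (steps 1–3 and 6–11, from 1); steps 4 and 5 make the alkylating agent 12.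

Steps most likely to fail, with one fallback each:

1. Step 11. What may go wrong: the oxocarbenium ion may lose H6 to give the aryl-conjugated enol ether, or be captured by the allyl alkene, faster than C4 migrates. The fallback sets out from 22 and comes back at 23; it closes the six-membered ring by an aldol bond C4–C5 instead of a shift. NaIO4 (THF/H2O, NaHCO3) should cleave the C8/C4 vicinal diol of 22 to (2S)-3-[(1R,2R,3S)-4,4-dimethoxy-2-methyl-5-oxo-1-(prop-2-en-1-yl)-3-(3,4,5-trimethoxyphenyl)cyclopentyl]-2-methoxypropanal F1. SmI2 (2.2 equiv, THF, −78 °C) should then remove one methoxy group of the α-keto ketal reductively to give the diiodosamarium enolate F2, which adds to the aldehyde (intramolecular Reformatsky-type aldol) to give 23. The C4 configuration would then depend on chelation of samarium by the C3 methoxy group and would have to be verified.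

2. Step 3. What may go wrong: elimination of H6 from the thionium or oxocarbenium ion (giving a 2-sulfanyl or 2-methoxy cyclopentenone) instead of capture by methanol. The fallback sets out from 3 and comes back at 8; it installs the methoxy group before the aryl group, so that sulfur is introduced by enolate chemistry and no thionium ion next to the benzylic C6–H is needed. α-Iodination of 3 (I2, pyridine, CH2Cl2) should give (S)-2-iodo-4-methylcyclopent-2-en-1-one F3. Copper-catalysed C–O coupling (CuI, 3,4,7,8-tetramethyl-1,10-phenanthroline, Cs2CO3, MeOH/toluene, 80 °C) should give (S)-2-methoxy-4-methylcyclopent-2-en-1-one F4. Conjugate addition of 4 (CuBr·SMe2, THF, −40 °C) should give the bromomagnesium enolate F5, which is sulfenylated with PhSO2SPh to 8; 8 is then taken to 9 with AgOSO2CF3/MeOH as in the last stage of step 3.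

3. Step 10. What may go wrong: poor site selectivity in the alkylation of the stannylene acetal (methylation at the C4 oxygen or double methylation), or premature Lewis-acid-induced ring expansion. The fallback sets out from 20 and comes back at 23; it inverts the last two operations, so that the two secondary hydroxyls are told apart by ring conformation and not by neighbour bulk. Triol 20 is rearranged first (Me3SiOSO2CF3 cat., CH2Cl2, −78 → −30 °C) to (1R,3S,4S,5S,6S,7R)-3,4-dihydroxy-5-methoxy-7-methyl-1-(prop-2-en-1-yl)-6-(3,4,5-trimethoxyphenyl)bicyclo[3.2.1]octan-8-one F6, in which the C3 hydroxyl is equatorial and the C4 hydroxyl axial. Its 3,4-O-dibutylstannylene acetal F7 (Bu2SnO, MeOH, reflux) should then be methylated (MeI, CsF, DMF) at the equatorial C3 oxygen to give 23.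

**Further compounds**

F1 | step 11 | (2S)-3-[(1R,2R,3S)-4,4-dimethoxy-2-methyl-5-oxo-1-(prop-2-en-1-yl)-3-(3,4,5-trimethoxyphenyl)cyclopentyl]-2-methoxypropanal | C=CC[C@]1(C[C@H](OC)C=O)C(=O)C(OC)(OC)[C@H](c2cc(OC)c(OC)c(OC)c2)[C@H]1C
F2 | step 11 | diiodosamarium enolate of F1 (C8–O–SmI2, C5=C8 enolate carrying OMe at C5) | C=CC[C@]1(C[C@H](OC)C=O)C(O[Sm](I)I)=C(OC)[C@H](c2cc(OC)c(OC)c(OC)c2)[C@H]1C
F3 | step 3 | (S)-2-iodo-4-methylcyclopent-2-en-1-one | O=C1C(I)=C[C@@H](C)C1
F4 | step 3 | (S)-2-methoxy-4-methylcyclopent-2-en-1-one | O=C1C(OC)=C[C@@H](C)C1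
F5 | step 3 | bromomagnesium enolate of trans-2-methoxy-4-methyl-3-(3,4,5-trimethoxyphenyl)cyclopentanone | Br[Mg]OC1=C(OC)[C@H](c2cc(OC)c(OC)c(OC)c2)[C@@H](C)C1
F6 | step 10 | (1R,3S,4S,5S,6S,7R)-3,4-dihydroxy-5-methoxy-7-methyl-1-(prop-2-en-1-yl)-6-(3,4,5-trimethoxyphenyl)bicyclo[3.2.1]octan-8-one | C=CC[C@]12C[C@H](O)[C@H](O)[C@](OC)(C1=O)[C@H](c1cc(OC)c(OC)c(OC)c1)[C@H]2C
F7 | step 10 | 3,4-O-dibutylstannylene acetal of F6 | C=CC[C@]12C[C@@H]3O[Sn](CCCC)(CCCC)O[C@@H]3[C@](OC)(C1=O)[C@H](c1cc(OC)c(OC)c(OC)c1)[C@H]2C
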